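**Strategy.** The 12-membered carbocycle is disconnected at the sp2–sp3 bond between the methyl-bearing carbon of one (Z)-alkene and the CH2 two bonds away from the ring carbon flanked by the quaternary centre and the spiro-oxirane. The precursor is a fully substituted cyclohexane (quaternary ester, trans-disposed arms, oxirane in place) that carries a vinyl group on one side and, on the other, a chain ending in a (Z)-alkenyl iodide. Hydroboration and intramolecular B-alkyl Suzuki coupling then close the macrocycle in one operation as the last ring, transferring the alkene geometry with retention. No stereocentre is formed in that step; all four are set on the monocycle.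

Key step: step 15

Remark: compounds 1, 7, 8 and 19 and all reagents are taken as commercial; monomeric formaldehyde is generated by cracking paraformaldehyde.

Step 1
Reactants: 1 neryl acetate
Product: 3 (2Z)-6,6-dimethoxy-3-methylhex-2-en-1-yl acetate, via aldehyde 2 (not isolated)
Conditions: O3 (1 equiv), pyridine, CH2Cl2/MeOH, −78 °C; Me2S; then p-TsOH (cat.), MeOH, rt
Reagents that add atoms: methanol, CO; ozone, [O-][O+]=O (supplies only the carbonyl oxygen of 2)
Why: Ozonolysis with reductive work-up and acid-catalysed acetalisation; the electron-rich terminal alkene should be cleaved ahead of the alkene deactivated by the allylic acetate, and the (Z)-alkene is untouched.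

Step 2
Reactants: 3 (2Z)-6,6-dimethoxy-3-methylhex-2-en-1-yl acetate
Product: 4 (2Z)-6,6-dimethoxy-3-methylhex-2-en-1-ol
Conditions: K2CO3, MeOH, rt
Reagents that add atoms: none
Why: Base-catalysed transesterification frees the allylic alcohol while the acetal is stable to base.

Step 3
Reactants: 4 (2Z)-6,6-dimethoxy-3-methylhex-2-en-1-ol
Product: 6 (2Z)-1-bromo-6,6-dimethoxy-3-methylhex-2-ene, via mesylate 5 (not isolated)
Conditions: MsCl, Et3N, THF, −40 °C; then LiBr, THF, 0 °C
Reagents that add atoms: lithium bromide, [Li+].[Br-]; methanesulfonyl chloride, CS(=O)(=O)Cl (present in 5 only)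
Why: Mesylation and SN2 displacement by bromide at low temperature should give the allylic bromide without acid and without loss of the (Z)-geometry.

Step 4
Reactants: 7 1,4-dioxaspiro[4.5]decan-7-one; 8 (R)-1-amino-2-(methoxymethyl)pyrrolidine (RAMP)
Product: 9 RAMP hydrazone of 7
Conditions: neat, 60 °C, 4 Å sieves
Reagents that add atoms: none
Why: Hydrazone condensation under neutral conditions installs the chiral auxiliary and leaves the ketal intact.

Step 5
Reactants: 9 RAMP hydrazone of 7; 6 (2Z)-1-bromo-6,6-dimethoxy-3-methylhex-2-ene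
Product: 11 RAMP hydrazone of the (8R)-8-alkylated ketone, via lithium azaenolate 10 (not isolated)
Conditions: LDA, THF, 0 °C; then 6, −100 → −78 °C
Reagents that add atoms: none
Why: Asymmetric hydrazone alkylation (RAMP method): deprotonation should occur at the CH2 remote from the ketal, and the chelated azaenolate should be alkylated on the face set by the auxiliary to give the (R)-configured carbon that carries the bridge, with SN2 retention of the (Z)-alkene.

Step 6
Reactants: 11 RAMP hydrazone of the (8R)-8-alkylated ketone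
Product: 12 (8R)-8-[(2Z)-6,6-dimethoxy-3-methylhex-2-en-1-yl]-1,4-dioxaspiro[4.5]decan-7-one
Conditions: CuCl2, THF/H2O (pH 7 buffer), rt; aq. NH3 work-up
Reagents that add atoms: water, O
Why: CuCl2-promoted hydrolytic hydrazone cleavage should release the α-substituted ketone without epimerisation and without touching the ketal or the dimethyl acetal.

Step 7
Reactants: 12 (8R)-8-[(2Z)-6,6-dimethoxy-3-methylhex-2-en-1-yl]-1,4-dioxaspiro[4.5]decan-7-one
Product: 14 enol triflate of 12 (C6=C7), via lithium enolate 13 (not isolated)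
Conditions: LDA, THF, −78 °C; then PhNTf2, −78 → 0 °C
Reagents that add atoms: N-phenylbis(trifluoromethanesulfonimide), O=S(=O)(N(c1ccccc1)S(=O)(=O)C(F)(F)F)C(F)(F)F
Why: Kinetic deprotonation at the CH2 rather than at the substituted CH, followed by O-triflation, should give the enol triflate with the stereocentre intact.

Step 8
Reactants: 14 enol triflate of 12
Product: 16 2-(trimethylsilyl)ethyl (8R)-8-[(2Z)-3-methyl-6-oxohex-2-en-1-yl]-1,4-dioxaspiro[4.5]dec-6-ene-7-carboxylate, via ketal ester 15 (not isolated)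
Conditions: Pd(OAc)2 (5 mol %), PPh3, CO (1 atm), Me3SiCH2CH2OH, Et3N, DMF, 50 °C; then PPTS, acetone/H2O, rt
Reagents that add atoms: carbon monoxide, [C-]#[O+]; 2-(trimethylsilyl)ethanol, C[Si](C)(C)CCO; water, O
Why: Palladium-catalysed alkoxycarbonylation of the enol triflate installs the carboxyl carbon as a fluoride-labile ester, and mild acid should then hydrolyse the acyclic dimethyl acetal in preference to the dioxolane, which is deactivated by the adjacent electron-poor alkene.

Step 9
Reactants: 16 aldehyde ketal ester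
Product: 18 2-(trimethylsilyl)ethyl (6R)-6-[(2Z,6Z)-7-iodo-3-methylocta-2,6-dien-1-yl]-3-oxocyclohex-1-ene-1-carboxylate, via ketal alkenyl iodide 17 (not isolated)
Conditions: EtPPh3I, n-BuLi, THF; I2, −78 °C; NaHMDS; then 16, −78 → −20 °C; then 2 M HCl, THF, rt
Reagents that add atoms: ethyltriphenylphosphonium iodide, CC[P+](c1ccccc1)(c1ccccc1)c1ccccc1.[I-]; iodine, II; water, O
Why: Wittig olefination with the α-iodo ylide (Stork–Zhao type) should give the (Z)-alkenyl iodide through the kinetically favoured cis-oxaphosphetane, and aqueous acid then unmasks the ketone as the conjugated enone.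

Step 10
Reactants: 18 enone ester; 19 5-bromo-2-methylpent-2-ene
Product: 22 2-(trimethylsilyl)ethyl (1S,2S,6R)-2-(hydroxymethyl)-6-[(2Z,6Z)-7-iodo-3-methylocta-2,6-dien-1-yl]-1-(4-methylpent-3-en-1-yl)-3-oxocyclohexane-1-carboxylate, via Grignard reagent 20 (not isolated), via magnesium enolate 21 (not isolated)
Conditions: 19, Mg, THF; CuBr·SMe2 (20 mol %), THF, −78 °C; then CH2O (gas), −78 → −40 °C; aq. NH4Cl
Reagents that add atoms: formaldehyde, C=O
Why: Copper-catalysed conjugate addition β to the ketone should occur anti to the neighbouring side chain and create the quaternary centre with the ester cis to that chain, and the enolate is then hydroxymethylated (aldol) anti to the now axial ester, which fixes the third contiguous stereocentre.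

Step 11
Reactants: 22 hydroxymethyl ketone
Product: 23 2-(trimethylsilyl)ethyl (1S,2S,6R)-2-(hydroxymethyl)-6-[(2Z,6Z)-7-iodo-3-methylocta-2,6-dien-1-yl]-3-methylidene-1-(4-methylpent-3-en-1-yl)cyclohexane-1-carboxylate
Conditions: Zn, CH2Br2, TiCl4 (pre-formed reagent, excess), THF/CH2Cl2, 0 °C → rt
Reagents that add atoms: dibromomethane, BrCBr
Why: Takai–Lombardo methylenation converts the hindered, enolisable ketone into the exocyclic alkene under non-basic conditions, so the adjacent stereocentre should not epimerise and retro-aldol loss of formaldehyde is avoided.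

Step 12
Reactants: 23 methylidene alcohol
Product: 24 2-(trimethylsilyl)ethyl (3S,4S,5S,6R)-4-(hydroxymethyl)-6-[(2Z,6Z)-7-iodo-3-methylocta-2,6-dien-1-yl]-5-(4-methylpent-3-en-1-yl)-1-oxaspiro[2.5]octane-5-carboxylate
Conditions: VO(acac)2 (5 mol %), t-BuOOH, CH2Cl2, 0 °C → rt
Reagents that add atoms: tert-butyl hydroperoxide, CC(C)(C)OO
Why: Hydroxyl-directed epoxidation of the homoallylic alcohol should deliver oxygen to the alkene face syn to the CH2OH group, giving the oxirane with oxygen trans to the ester, and should leave the isolated trisubstituted alkenes untouched.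

Step 13
Reactants: 24 epoxy alcohol
Product: 25 2-(trimethylsilyl)ethyl (3S,4R,5S,6R)-4-formyl-6-[(2Z,6Z)-7-iodo-3-methylocta-2,6-dien-1-yl]-5-(4-methylpent-3-en-1-yl)-1-oxaspiro[2.5]octane-5-carboxylate
Conditions: Dess–Martin periodinane, NaHCO3, CH2Cl2, 0 °C
Reagents that add atoms: none
Why: Dess–Martin oxidation under buffered, non-epimerising conditions gives the aldehyde.

Step 14
Reactants: 25 epoxy aldehyde
Product: 26 2-(trimethylsilyl)ethyl (3S,4R,5S,6R)-4-ethenyl-6-[(2Z,6Z)-7-iodo-3-methylocta-2,6-dien-1-yl]-5-(4-methylpent-3-en-1-yl)-1-oxaspiro[2.5]octane-5-carboxylate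
Conditions: Ph3PCH3Br, KHMDS, THF, −78 → 0 °C
Reagents that add atoms: methyltriphenylphosphonium bromide, C[P+](c1ccccc1)(c1ccccc1)c1ccccc1.[Br-]
Why: Wittig methylenation at low temperature should provide the vinyl group, the future two-carbon arm of the bridge, faster than enolisation towards the β-oxirane can occur.

Step 15
Reactants: 26 vinyl epoxide bearing the (Z)-alkenyl iodide
Product: 28 2-(trimethylsilyl)ethyl ester of the target acid, via B-alkyl-9-BBN 27 (not isolated)
Conditions: 9-BBN-H, THF, rt; then slow addition to Pd(dppf)Cl2 (20 mol %), AsPh3, Cs2CO3, DMF/THF/H2O, 50 °C (final 1 mM)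
Reagents that add atoms: none
Why: Anti-Markovnikov hydroboration of the only monosubstituted alkene gives a primary B-alkyl-9-BBN; oxidative addition of zerovalent palladium into the (Z)-alkenyl iodide, base-assisted transmetalation and C(sp3)–C(sp2) reductive elimination then join the two chain ends. The closest known reaction type is the intramolecular B-alkyl Suzuki–Miyaura coupling, an established way to close macrocyclic trisubstituted alkenes. The 12-membered ring closes by macrocyclisation through a 13-membered palladacycle under high dilution; the cyclohexane and the oxirane are already present, so no ring is formed afterwards. No stereocentre is created: the trans relation of the two arms across the quaternary carbon was fixed in steps 5 and 10, and the (Z)-geometry of the new ring alkene is carried over with retention from the alkenyl iodide. The step needs chemoselective hydroboration (vinyl group only, not the three trisubstituted alkenes, ester or oxirane) and ring closure in preference to oligomerisation. The first should be secured by the steric demand of 9-BBN, the second by slow addition and by the two (Z)-alkenes, which bend the nine-carbon bridge back towards the ring.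

Step 16
Reactants: 28 2-(trimethylsilyl)ethyl ester of the target acid
Product: 29 target acid CNP0116395.1
Conditions: TBAF, THF, 0 °C → rt; pH 5 phosphate buffer work-up
Reagents that add atoms: none
Why: Fluoride-induced fragmentation of the 2-(trimethylsilyl)ethyl ester (β-elimination at silicon) should free the hindered acid without a nucleophile attacking the carbonyl or the oxirane.

**Compound list**

1 | neryl acetate, (2Z)-3,7-dimethylocta-2,6-dien-1-yl acetate | CC(=O)OC/C=C(/C)CCC=C(C)C | starting material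
2 | (2Z)-3-methyl-6-oxohex-2-en-1-yl acetate | CC(=O)OC/C=C(/C)CCC=O | intermediate
3 | (2Z)-6,6-dimethoxy-3-methylhex-2-en-1-yl acetate | CC(=O)OC/C=C(/C)CCC(OC)OC | intermediate
4 | (2Z)-6,6-dimethoxy-3-methylhex-2-en-1-ol | OC/C=C(/C)CCC(OC)OC | intermediate
5 | (2Z)-6,6-dimethoxy-3-methylhex-2-en-1-yl methanesulfonate | CS(=O)(=O)OC/C=C(/C)CCC(OC)OC | intermediate
6 | (2Z)-1-bromo-6,6-dimethoxy-3-methylhex-2-ene | BrC/C=C(/C)CCC(OC)OC | intermediate
7 | 1,4-dioxaspiro[4.5]decan-7-one | O=C1CCCC2(C1)OCCO2 | starting material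
8 | (R)-1-amino-2-(methoxymethyl)pyrrolidine (RAMP) | COC[C@H]1CCCN1N | starting material
9 | RAMP hydrazone of 7 (C=N geometry not fixed) | COC[C@H]1CCCN1N=C1CCCC2(C1)OCCO2 | intermediate
10 | lithium azaenolate of 9 (C7=C8) | COC[C@H]1CCCN1N([Li])C1=CCCC2(C1)OCCO2 | intermediate
11 | RAMP hydrazone of (8R)-8-[(2Z)-6,6-dimethoxy-3-methylhex-2-en-1-yl]-1,4-dioxaspiro[4.5]decan-7-one | COC[C@H]1CCCN1N=C1CC2(CC[C@@H]1C/C=C(/C)CCC(OC)OC)OCCO2 | intermediate
12 | (8R)-8-[(2Z)-6,6-dimethoxy-3-methylhex-2-en-1-yl]-1,4-dioxaspiro[4.5]decan-7-one | O=C1CC2(CC[C@@H]1C/C=C(/C)CCC(OC)OC)OCCO2 | intermediate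
13 | lithium enolate of 12 (C6=C7) | [Li]OC1=CC2(CC[C@@H]1C/C=C(/C)CCC(OC)OC)OCCO2 | intermediate
14 | (8R)-8-[(2Z)-6,6-dimethoxy-3-methylhex-2-en-1-yl]-1,4-dioxaspiro[4.5]dec-6-en-7-yl trifluoromethanesulfonate | FC(F)(F)S(=O)(=O)OC1=CC2(CC[C@@H]1C/C=C(/C)CCC(OC)OC)OCCO2 | intermediate
15 | 2-(trimethylsilyl)ethyl (8R)-8-[(2Z)-6,6-dimethoxy-3-methylhex-2-en-1-yl]-1,4-dioxaspiro[4.5]dec-6-ene-7-carboxylate | C[Si](C)(C)CCOC(=O)C1=CC2(CC[C@@H]1C/C=C(/C)CCC(OC)OC)OCCO2 | intermediate
16 | 2-(trimethylsilyl)ethyl (8R)-8-[(2Z)-3-methyl-6-oxohex-2-en-1-yl]-1,4-dioxaspiro[4.5]dec-6-ene-7-carboxylate | C[Si](C)(C)CCOC(=O)C1=CC2(CC[C@@H]1C/C=C(/C)CCC=O)OCCO2 | intermediate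
17 | 2-(trimethylsilyl)ethyl (8R)-8-[(2Z,6Z)-7-iodo-3-methylocta-2,6-dien-1-yl]-1,4-dioxaspiro[4.5]dec-6-ene-7-carboxylate | C[Si](C)(C)CCOC(=O)C1=CC2(CC[C@@H]1C/C=C(/C)CC/C=C(/C)I)OCCO2 | intermediate
18 | 2-(trimethylsilyl)ethyl (6R)-6-[(2Z,6Z)-7-iodo-3-methylocta-2,6-dien-1-yl]-3-oxocyclohex-1-ene-1-carboxylate | C[Si](C)(C)CCOC(=O)C1=CC(=O)CC[C@@H]1C/C=C(/C)CC/C=C(/C)I | intermediate
19 | 5-bromo-2-methylpent-2-ene | CC(C)=CCCBr | starting material
20 | (4-methylpent-3-en-1-yl)magnesium bromide | CC(C)=CCC[Mg]Br | intermediate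
21 | bromomagnesium enolate of the conjugate adduct of 18 | CC(C)=CCC[C@]1(C(=O)OCC[Si](C)(C)C)[C@@H](C/C=C(/C)CC/C=C(/C)I)CCC(O[Mg]Br)=C1 | intermediate
22 | 2-(trimethylsilyl)ethyl (1S,2S,6R)-2-(hydroxymethyl)-6-[(2Z,6Z)-7-iodo-3-methylocta-2,6-dien-1-yl]-1-(4-methylpent-3-en-1-yl)-3-oxocyclohexane-1-carboxylate (ester cis to the dienyl arm, trans to CH2OH) | CC(C)=CCC[C@]1(C(=O)OCC[Si](C)(C)C)[C@@H](C/C=C(/C)CC/C=C(/C)I)CCC(=O)[C@@H]1CO | intermediate
23 | 3-methylidene analogue of 22, (1S,2S,6R) | CC(C)=CCC[C@]1(C(=O)OCC[Si](C)(C)C)[C@@H](C/C=C(/C)CC/C=C(/C)I)CCC(=C)[C@@H]1CO | intermediate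
24 | 2-(trimethylsilyl)ethyl (3S,4S,5S,6R)-4-(hydroxymethyl)-6-[(2Z,6Z)-7-iodo-3-methylocta-2,6-dien-1-yl]-5-(4-methylpent-3-en-1-yl)-1-oxaspiro[2.5]octane-5-carboxylate (oxirane O cis to CH2OH, trans to ester) | CC(C)=CCC[C@]1(C(=O)OCC[Si](C)(C)C)[C@@H](C/C=C(/C)CC/C=C(/C)I)CC[C@@]2(CO2)[C@@H]1CO | intermediate
25 | 4-formyl analogue of 24, (3S,4R,5S,6R) | CC(C)=CCC[C@]1(C(=O)OCC[Si](C)(C)C)[C@@H](C/C=C(/C)CC/C=C(/C)I)CC[C@@]2(CO2)[C@@H]1C=O | intermediate
26 | 4-ethenyl analogue of 24, (3S,4R,5S,6R) | CC(C)=CCC[C@]1(C(=O)OCC[Si](C)(C)C)[C@@H](C/C=C(/C)CC/C=C(/C)I)CC[C@@]2(CO2)[C@@H]1C=C | intermediate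
27 | B-alkyl-9-BBN from 26 (boron on the terminal carbon of the former vinyl group) | CC(C)=CCC[C@]1(C(=O)OCC[Si](C)(C)C)[C@@H](C/C=C(/C)CC/C=C(/C)I)CC[C@@]2(CO2)[C@@H]1CCB3C4CCCC3CCC4 | intermediate
28 | 2-(trimethylsilyl)ethyl ester of 29 | CC(C)=CCC[C@]1(C(=O)OCC[Si](C)(C)C)[C@H]2C/C=C(/C)CC/C=C(/C)CC[C@H]1[C@@]1(CC2)CO1 | intermediate
29 | (1R,3Z,7Z,11R,12S,15S)-4,8-dimethyl-15-(4-methylpent-3-en-1-yl)spiro[bicyclo[9.3.1]pentadeca-3,7-diene-12,2'-oxirane]-15-carboxylic acid | CC(C)=CCC[C@]1(C(=O)O)[C@H]2C/C=C(/C)CC/C=C(/C)CC[C@H]1[C@@]1(CC2)CO1 | target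

**Totals.** Total steps: 16. Longest linear sequence: 15 (steps 1–3 and 5–16).

**Steps most likely to fail**

Step 15 (macrocyclisation). Oligomerisation may outrun ring closure, and protodeboronation or β-hydride elimination may consume the alkyl partner before transmetalation. The fallback closes the same bond through an organozinc prepared and purified stepwise. Setting out from 26, hydroboration with 9-BBN and oxidation (NaBO3) should give the primary alcohol F1, and iodination (I2, PPh3, imidazole, 0 °C) the primary iodide F2. Zinc insertion (Zn dust, LiCl, THF, 40 °C), which should spare the alkenyl iodide, would give the alkylzinc iodide F3. Intramolecular Negishi coupling (Pd2(dba)3, SPhos, THF, high dilution) would then return to the route at 28.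

Step 10 (conjugate addition and hydroxymethylation). Trapping of the hindered enolate may be incomplete or unselective through proton transfer, double hydroxymethylation or attack syn to the ester, and 1,2-addition may compete. The fallback separates the two events. Setting out from 18, the copper-catalysed addition is run with Me3SiCl to give the trimethylsilyl enol ether F4, which is purified. F4 is then hydroxymethylated in a Mukaiyama aldol reaction (aqueous formaldehyde, Yb(OTf)3, THF), returning to the route at 22.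

Step 7 (enol triflate). Deprotonation on the substituted side would erase the stereocentre, and β-elimination could open the ketal. The fallback is a Shapiro sequence. Setting out from 12, condensation with 2,4,6-triisopropylbenzenesulfonyl hydrazide gives the hydrazone F5. n-BuLi (2.2 equiv, THF/TMEDA, −78 → 0 °C) should generate the less substituted vinyllithium F6 by syn-directed deprotonation of the CH2. Quenching with 2-(trimethylsilyl)ethyl chloroformate returns to the route at 15, which is carried on through the acid treatment of step 8.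

Further compounds
F1 | step 15 | primary alcohol from hydroboration–oxidation of 26 (2-hydroxyethyl arm) | CC(C)=CCC[C@]1(C(=O)OCC[Si](C)(C)C)[C@@H](C/C=C(/C)CC/C=C(/C)I)CC[C@@]2(CO2)[C@@H]1CCO
F2 | step 15 | corresponding primary iodide (2-iodoethyl arm) | CC(C)=CCC[C@]1(C(=O)OCC[Si](C)(C)C)[C@@H](C/C=C(/C)CC/C=C(/C)I)CC[C@@]2(CO2)[C@@H]1CCI
F3 | step 15 | alkylzinc iodide from F2 | CC(C)=CCC[C@]1(C(=O)OCC[Si](C)(C)C)[C@@H](C/C=C(/C)CC/C=C(/C)I)CC[C@@]2(CO2)[C@@H]1CC[Zn]I
F4 | step 10 | trimethylsilyl enol ether of the conjugate adduct of 18 | CC(C)=CCC[C@]1(C(=O)OCC[Si](C)(C)C)[C@@H](C/C=C(/C)CC/C=C(/C)I)CCC(O[Si](C)(C)C)=C1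
F5 | step 7 | 2,4,6-triisopropylbenzenesulfonylhydrazone of 12 | CC(C)c1cc(C(C)C)c(S(=O)(=O)NN=C2CC3(CC[C@@H]2C/C=C(/C)CCC(OC)OC)OCCO3)c(C(C)C)c1
F6 | step 7 | vinyllithium from F5 (lithium on C7, C6=C7) | [Li]C1=CC2(CC[C@@H]1C/C=C(/C)CCC(OC)OC)OCCO2
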